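**Plan**

- Numbering: ring A is the oxane O1, C2 (methyl, dienyl), C3, C4, C5 (Br), C6 (two methyls); the chain is C7=C8–C9=C10 (methyl on C10); ring B is the cyclohexane C1'–C6' with C4' (methyl, OH) and C5' (Br).
- Cuts: C7=C8 first (cross metathesis), then C5'–Br, the C4'/C5' oxygens, and finally C2'–C3' together with C6'–C1' of ring B; in ring A, O1–C6 and C5–Br are cut together.
- Enabling feature: in ring B the methyl-bearing C4' lies para to C1', and C1' carries the C10–C8 chain at the enal level, so ring B plus C8–C10 is isoprene added to the vinyl end of (E)-3-methylpenta-2,4-dienal.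
- Forward order: ring B closes first in that [4+2]; its alkene is epoxidised and hydrolysed, the aldehyde methylenated and the C5' hydroxyl exchanged for bromide. Ring A closes separately by bromoetherification of (S)-linalool made from geraniol, and the halves are joined last at C7=C8.
- Stereochemistry: C1' from the chiral acid in the cycloaddition; C4' and C5' relayed from C1' (trans-diaxial epoxide opening, then SN2 inversion at C5'); C2 from the Sharpless epoxidation; C5 from the bromoetherification (epimers separated); C9=C10 (E) from the enynol, C7=C8 (E) from the metathesis.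

Key step: step 3

Remark: the route is written for the enantiomer of the acid catalyst that exposes the Si face of the vinyl CH of the dienal; which hand of the catalyst does this has to be found by experiment.

**Route**

Step 1
Reactants: 1 (E)-3-methylpent-2-en-4-yn-1-ol
Product: 2 (E)-3-methylpenta-2,4-dien-1-ol
Conditions: H2 (1 atm, 1 equiv taken up), Pd/CaCO3 poisoned with Pb(OAc)2, quinoline, EtOAc, rt
Reagents that add atoms: none
Why: Semihydrogenation over the Pb(OAc)2-poisoned Pd/CaCO3 catalyst (Lindlar reduction) should reduce the terminal alkyne to the vinyl group and stop there, leaving the (E) trisubstituted alkene and the allylic alcohol untouched.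

Step 2
Reactants: 2 (E)-3-methylpenta-2,4-dien-1-ol
Product: 3 (E)-3-methylpenta-2,4-dienal
Conditions: activated MnO2 (excess), CH2Cl2, rt; filtered and used at once as a cold solution
Reagents that add atoms: none
Why: MnO2 allylic oxidation should convert the primary allylic alcohol into the aldehyde without touching the diene or its (E) geometry.

Step 3
Reactants: 3 (E)-3-methylpenta-2,4-dienal; 4 isoprene
Product: 5 (E)-3-[(R)-4-methylcyclohex-3-en-1-yl]but-2-enal
Conditions: confined chiral imidodiphosphorimidate Brønsted acid (binaphthyl backbone, 3,3'-aryl groups, N-triflyl groups; 3 mol %), isoprene in fivefold excess, CH2Cl2, −78 °C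
Reagents that add atoms: none
Why: Proposed new method: the acid protonates or tightly hydrogen-bonds the aldehyde oxygen of the s-trans dienal 3, which lowers the LUMO of the whole conjugated system and places large coefficients on C10 and on the terminal vinyl carbon (future C2'), so isoprene should add across the vinyl group in a concerted, asynchronous [4+2] in which the C3'–C2' bond leads and the C6'–C1' bond follows. The closest known reaction types are enantioselective Diels–Alder reactions of enals with isoprene or butadiene under chiral oxazaborolidinium or confined imidodiphosphorimidate acids, and 1,6-additions to vinylogous iminium ions; using the remote alkene of an acid-activated dienal as the dienophile is the untested part. Ring B closes as a cyclohexene by an intermolecular six-membered [4+2] cycloaddition, both new bonds forming suprafacially on diene and dienophile. C1' is the only new stereocentre and is controlled by the catalyst pocket alone, which has to expose the Si face of the vinyl CH to the diene. The step needs site selectivity (vinyl group over the C9=C10 alkene and over hetero-Diels–Alder addition at C=O), which the C10 methyl (a quaternary centre would have to form) and low temperature with excess diene should secure; para regioselectivity, which follows from pairing the most nucleophilic isoprene terminus with the most electrophilic dienal terminus; and enantioface selectivity, which rests on the confined anion only and is the weak point.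

Step 4
Reactants: 5 (E)-3-[(R)-4-methylcyclohex-3-en-1-yl]but-2-enal
Product: 6 (E)-3-[(3R)-6-methyl-7-oxabicyclo[4.1.0]heptan-3-yl]but-2-enal, as the mixture of both epoxide diastereomers
Conditions: mCPBA (1.05 equiv), CH2Cl2, 0 °C; aqueous NaHCO3/Na2S2O3 work-up
Reagents that add atoms: mCPBA, O=C(OO)c1cccc(Cl)c1
Why: Prilezhaev epoxidation should take the electron-rich trisubstituted ring alkene far faster than the electron-poor enal alkene, and no facial control is needed because both epoxides converge in step 5.

Step 5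
Reactants: 6 epoxide mixture
Product: 7 (E)-3-[(1R,3S,4S)-3,4-dihydroxy-4-methylcyclohexyl]but-2-enal
Conditions: 1% aqueous H2SO4, THF, 0 °C
Reagents that add atoms: water, O
Why: Acid-catalysed epoxide hydrolysis under Fürst–Plattner control should open each epoxide trans-diaxially (water at C4' in the epoxide whose oxygen is trans to the side chain, at C5' in the one whose oxygen is cis), so both give the same diol with the C4' hydroxyl cis and the C5' hydroxyl trans to the C1' side chain.

Step 6
Reactants: 7 (E)-3-[(1R,3S,4S)-3,4-dihydroxy-4-methylcyclohexyl]but-2-enal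
Product: 8 (1S,2S,4R)-1-methyl-4-[(2E)-penta-2,4-dien-2-yl]cyclohexane-1,2-diol
Conditions: Ph3PCH3Br (3.5 equiv), KOtBu (3.3 equiv), THF, 0 °C; then 7, 0 °C to rt
Reagents that add atoms: methyltriphenylphosphonium bromide, C[P+](c1ccccc1)(c1ccccc1)c1ccccc1.[Br-]
Why: Wittig methylenation with excess ylide (two equivalents are held by the hydroxyl groups) should turn the aldehyde into the terminal vinyl group and give the (E)-diene without touching a stereocentre.

Step 7
Reactants: 8 (1S,2S,4R)-1-methyl-4-[(2E)-penta-2,4-dien-2-yl]cyclohexane-1,2-diol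
Product: 9 (1S,2S,5R)-2-hydroxy-2-methyl-5-[(2E)-penta-2,4-dien-2-yl]cyclohexyl chloromethanesulfonate
Conditions: ClCH2SO2Cl (1.2 equiv), pyridine, CH2Cl2, 0 °C
Reagents that add atoms: chloromethanesulfonyl chloride, ClCS(=O)(=O)Cl
Why: Selective O-sulfonylation should take the secondary C5' hydroxyl and leave the hindered tertiary C4' hydroxyl free, with retention at C5' because only the O–H bond is broken.

Step 8
Reactants: 9 (1S,2S,5R)-2-hydroxy-2-methyl-5-[(2E)-penta-2,4-dien-2-yl]cyclohexyl chloromethanesulfonate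
Product: 10 (1S,2R,4R)-2-bromo-1-methyl-4-[(2E)-penta-2,4-dien-2-yl]cyclohexan-1-ol
Conditions: LiBr (5 equiv), DMF, 25–40 °C, no base
Reagents that add atoms: lithium bromide, [Li+].[Br-]
Why: SN2 displacement of the axial chloromethanesulfonate (a better nucleofuge than mesylate, so mild conditions suffice) by bromide should invert C5' and place bromine equatorial, cis to the C4' hydroxyl and to the side chain, while the absence of base keeps the neighbouring hydroxyl from closing to the epoxide.

Step 9
Reactants: 11 geraniol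
Product: 12 (2S,3S)-2,3-epoxygeraniol
Conditions: Ti(OiPr)4 (5 mol %), L-(+)-diethyl tartrate (7 mol %), t-BuOOH (1.5 equiv), 4 Å molecular sieves, CH2Cl2, −20 °C
Reagents that add atoms: tert-butyl hydroperoxide, CC(C)(C)OO
Why: Sharpless asymmetric epoxidation with the Ti(OiPr)4/L-(+)-diethyl tartrate catalyst should deliver oxygen to one face of the allylic alcohol alkene only, setting C3 as (S) (the future C2 of ring A) and leaving the remote alkene alone.

Step 10
Reactants: 12 (2S,3S)-2,3-epoxygeraniol
Product: 13 (2R,3S)-2-(iodomethyl)-3-methyl-3-(4-methylpent-3-en-1-yl)oxirane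
Conditions: PPh3, I2, imidazole, Et2O/MeCN (3:1), 0 °C
Reagents that add atoms: iodine, II
Why: Appel-type iodination (Garegg–Samuelsson conditions) should replace the primary hydroxyl by iodide through SN2 at CH2, leaving both epoxide carbons untouched.

Step 11
Reactants: 13 (2R,3S)-2-(iodomethyl)-3-methyl-3-(4-methylpent-3-en-1-yl)oxirane
Product: 14 (S)-linalool
Conditions: Zn dust, AcOH, MeOH, 0 °C to rt
Reagents that add atoms: none
Why: Reductive elimination (zinc insertion into the C–I bond, then β-elimination with epoxide opening) should give the tertiary allylic alcohol with the C–O bond at the carbinol carbon intact, so the (S) configuration is carried over.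

Step 12
Reactants: 14 (S)-linalool
Product: 15 (2S,5R)-5-bromo-2-ethenyl-2,6,6-trimethyloxane (bromine trans to the vinyl group)
Conditions: 2,4,4,6-tetrabromocyclohexa-2,5-dienone (1.1 equiv), MeNO2, 0 °C to rt, dark; chromatography
Reagents that add atoms: 2,4,4,6-tetrabromocyclohexa-2,5-dienone, O=C1C(Br)=CC(Br)(Br)C=C1Br
Why: Bromoetherification (6-endo, Markovnikov) should open the bromonium ion of the trisubstituted alkene at its tertiary carbon with the tertiary hydroxyl, anti to bromine; C2 is carried over from linalool, and C5 forms as both epimers, from which the (2S,5R) isomer is separated together with removal of the tetrahydrofuran regioisomers.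

Step 13
Reactants: 10 (1S,2R,4R)-2-bromo-1-methyl-4-[(2E)-penta-2,4-dien-2-yl]cyclohexan-1-ol; 15 (2S,5R)-5-bromo-2-ethenyl-2,6,6-trimethyloxane
Product: 16 (1S,2R,4R)-2-bromo-4-[(2E,4E)-5-[(2S,5R)-5-bromo-2,6,6-trimethyloxan-2-yl]penta-2,4-dien-2-yl]-1-methylcyclohexan-1-ol (target)
Conditions: second-generation Hoveyda–Grubbs catalyst RuCl2(H2IMes)(=CH-C6H4-2-OiPr) (10 mol %), the vinyl oxane in threefold excess, CH2Cl2, 40 °C, argon sweep to remove ethylene
Reagents that add atoms: none
Why: Olefin cross metathesis between the terminal alkene of the diene (fast partner) and the vinyl group on the fully substituted C2 (slow, non-dimerising partner, used in excess) should release ethylene and form C7=C8 as the (E) alkene because it is flanked by a quaternary carbon, while the trisubstituted C9=C10 alkene is too hindered to react.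

**Compound list**

1 | (E)-3-methylpent-2-en-4-yn-1-ol | C#C/C(C)=C/CO | starting material
2 | (E)-3-methylpenta-2,4-dien-1-ol | C=C/C(C)=C/CO | intermediate
3 | (E)-3-methylpenta-2,4-dienal | C/C(=C\C=O)C=C | intermediate
4 | isoprene | C=CC(C)=C | starting material
5 | (E)-3-[(R)-4-methylcyclohex-3-en-1-yl]but-2-enal | C/C(=C\C=O)[C@@H]1CCC(C)=CC1 | intermediate
6 | (E)-3-[(3R)-6-methyl-7-oxabicyclo[4.1.0]heptan-3-yl]but-2-enal, mixture of the (1'R,4'S,5'R) epoxide (oxygen cis to the side chain) and the (1'R,4'R,5'S) epoxide (oxygen trans) | C/C(=C\C=O)[C@@H]1CCC2(C)OC2C1 | intermediate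
7 | (E)-3-[(1R,3S,4S)-3,4-dihydroxy-4-methylcyclohexyl]but-2-enal | C/C(=C\C=O)[C@@H]1CC[C@](C)(O)[C@@H](O)C1 | intermediate
8 | (1S,2S,4R)-1-methyl-4-[(2E)-penta-2,4-dien-2-yl]cyclohexane-1,2-diol | C/C(=C\C=C)[C@@H]1CC[C@](C)(O)[C@@H](O)C1 | intermediate
9 | (1S,2S,5R)-2-hydroxy-2-methyl-5-[(2E)-penta-2,4-dien-2-yl]cyclohexyl chloromethanesulfonate | C/C(=C\C=C)[C@@H]1CC[C@](C)(O)[C@@H](OS(=O)(=O)CCl)C1 | intermediate
10 | (1S,2R,4R)-2-bromo-1-methyl-4-[(2E)-penta-2,4-dien-2-yl]cyclohexan-1-ol | C/C(=C\C=C)[C@@H]1CC[C@](C)(O)[C@H](Br)C1 | intermediate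
11 | geraniol | CC(C)=CCC/C(C)=C/CO | starting material
12 | (2S,3S)-2,3-epoxygeraniol, [(2S,3S)-3-methyl-3-(4-methylpent-3-en-1-yl)oxiran-2-yl]methanol | CC(C)=CCC[C@]1(C)O[C@H]1CO | intermediate
13 | (2R,3S)-2-(iodomethyl)-3-methyl-3-(4-methylpent-3-en-1-yl)oxirane | CC(C)=CCC[C@]1(C)O[C@H]1CI | intermediate
14 | (S)-linalool, (3S)-3,7-dimethylocta-1,6-dien-3-ol | CC(C)=CCC[C@](C)(O)C=C | intermediate
15 | (2S,5R)-5-bromo-2-ethenyl-2,6,6-trimethyloxane [(3R,6S)-3-bromo-6-ethenyl-2,2,6-trimethyloxane] | C=C[C@]1(C)CC[C@@H](Br)C(C)(C)O1 | intermediate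
16 | (1S,2R,4R)-2-bromo-4-[(2E,4E)-5-[(2S,5R)-5-bromo-2,6,6-trimethyloxan-2-yl]penta-2,4-dien-2-yl]-1-methylcyclohexan-1-ol | C/C(=C\C=C\[C@]1(C)CC[C@@H](Br)C(C)(C)O1)[C@@H]1CC[C@](C)(O)[C@H](Br)C1 | target

**Count**

Total: 13 steps. Longest linear sequence: 9 steps (steps 1–8 and 13); the ring A branch is steps 9–12.

**Steps most likely to fail**

Step 3 (proposed new method). The chiral pocket may discriminate poorly between the two faces of a vinyl group that lies far from the bound carbonyl. Hetero-Diels–Alder addition at the carbonyl or acid-induced oligomerisation of the diene may also outrun the wanted cycloaddition. The fallback sets out from isoprene 4 and returns at 5 by way of an auxiliary-controlled acrylate Diels–Alder reaction. 4 and (S)-3-acryloyl-4-benzyloxazolidin-2-one with Et2AlCl in CH2Cl2 at −100 °C should give (4S)-4-benzyl-3-[(1R)-4-methylcyclohex-3-ene-1-carbonyl]oxazolidin-2-one F1, the benzyl group shielding one face of the chelated acrylimide. LiOH/H2O2 should then cleave the auxiliary to (R)-4-methylcyclohex-3-ene-1-carboxylic acid F2, and MeLi (2.2 equiv) should convert the acid into 1-[(1R)-4-methylcyclohex-3-en-1-yl]ethan-1-one F3. Horner–Wadsworth–Emmons reaction with triethyl phosphonoacetate and NaH should give ethyl (E)-3-[(R)-4-methylcyclohex-3-en-1-yl]but-2-enoate F4, the (E) isomer being separated from the (Z) isomer. i-Bu2AlH should reduce the ester to (E)-3-[(R)-4-methylcyclohex-3-en-1-yl]but-2-en-1-ol F5, and MnO2 oxidation returns to 5.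

Step 8. Substitution at C5' is slowed by the fully substituted C4' next to it, so E2 elimination toward C6' or closure of the anti C4' hydroxyl onto C5' (epoxide, then reopening by bromide with the wrong configuration) may compete. The fallback sets out from 8 and returns at 10; it masks the tertiary hydroxyl and uses a triflate at low temperature. Ac2O/pyridine should acetylate only the secondary hydroxyl, giving (1S,2S,5R)-2-hydroxy-2-methyl-5-[(2E)-penta-2,4-dien-2-yl]cyclohexyl acetate F6, and Et3SiOTf/2,6-lutidine should then silylate the tertiary hydroxyl, giving (1S,2S,5R)-2-methyl-5-[(2E)-penta-2,4-dien-2-yl]-2-(triethylsilyloxy)cyclohexyl acetate F7. K2CO3/MeOH should remove the acetate, giving (1S,2S,5R)-2-methyl-5-[(2E)-penta-2,4-dien-2-yl]-2-(triethylsilyloxy)cyclohexan-1-ol F8, which Tf2O/pyridine at −40 °C should convert into (1S,2S,5R)-2-methyl-5-[(2E)-penta-2,4-dien-2-yl]-2-(triethylsilyloxy)cyclohexyl trifluoromethanesulfonate F9. Bu4NBr at −20 to 0 °C should displace the triflate with inversion, giving {[(1S,2R,4R)-2-bromo-1-methyl-4-[(2E)-penta-2,4-dien-2-yl]cyclohexyl]oxy}triethylsilane F10, and HF·pyridine removes the silyl group and returns to 10.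

Step 13. The vinyl group on the fully substituted C2 of 15 may fail to enter the catalytic cycle, so that the diene 10 only homodimerises or degrades on the ruthenium carbene. The fallback sets out from 7 and 15 and returns at 16; it forms C7=C8 by Julia–Kocienski olefination. 7 is sulfonylated as in step 7 to (1S,2S,5R)-2-hydroxy-2-methyl-5-[(2E)-4-oxobut-2-en-2-yl]cyclohexyl chloromethanesulfonate F11, and LiBr as in step 8 should give (2E)-3-[(1R,3R,4S)-3-bromo-4-hydroxy-4-methylcyclohexyl]but-2-enal F12. Luche reduction (NaBH4, CeCl3·7H2O, MeOH) should give (1S,2R,4R)-2-bromo-4-[(2E)-4-hydroxybut-2-en-2-yl]-1-methylcyclohexan-1-ol F13. Mitsunobu thioetherification (1-phenyl-1H-tetrazole-5-thiol, PPh3, DIAD) at the primary allylic hydroxyl should give (1S,2R,4R)-2-bromo-1-methyl-4-[(2E)-4-[(1-phenyl-1H-tetrazol-5-yl)sulfanyl]but-2-en-2-yl]cyclohexan-1-ol F14, and oxidation with H2O2 and (NH4)6Mo7O24·4H2O should give (1S,2R,4R)-2-bromo-1-methyl-4-[(2E)-4-[(1-phenyl-1H-tetrazol-5-yl)sulfonyl]but-2-en-2-yl]cyclohexan-1-ol F15. Ozonolysis of 15 (O3, CH2Cl2, −78 °C; Me2S) should give (2S,5R)-5-bromo-2,6,6-trimethyloxane-2-carbaldehyde F16. KN(SiMe3)2 (2.1 equiv) in THF at −78 °C should then join F15 and F16 to 16, the non-enolisable α-quaternary aldehyde favouring the (E) alkene.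

**Further compounds**

F1 | step 3 | (4S)-4-benzyl-3-[(1R)-4-methylcyclohex-3-ene-1-carbonyl]oxazolidin-2-one | O=C([C@@H]1CCC(C)=CC1)N1[C@@H](Cc2ccccc2)COC1=O
F2 | step 3 | (R)-4-methylcyclohex-3-ene-1-carboxylic acid | OC(=O)[C@@H]1CCC(C)=CC1
F3 | step 3 | 1-[(1R)-4-methylcyclohex-3-en-1-yl]ethan-1-one | CC(=O)[C@@H]1CCC(C)=CC1
F4 | step 3 | ethyl (E)-3-[(R)-4-methylcyclohex-3-en-1-yl]but-2-enoate | C/C(=C\C(=O)OCC)[C@@H]1CCC(C)=CC1
F5 | step 3 | (E)-3-[(R)-4-methylcyclohex-3-en-1-yl]but-2-en-1-ol | C/C(=C\CO)[C@@H]1CCC(C)=CC1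
F6 | step 8 | (1S,2S,5R)-2-hydroxy-2-methyl-5-[(2E)-penta-2,4-dien-2-yl]cyclohexyl acetate | C/C(=C\C=C)[C@@H]1CC[C@](C)(O)[C@@H](OC(C)=O)C1
F7 | step 8 | (1S,2S,5R)-2-methyl-5-[(2E)-penta-2,4-dien-2-yl]-2-(triethylsilyloxy)cyclohexyl acetate | C/C(=C\C=C)[C@@H]1CC[C@](C)(O[Si](CC)(CC)CC)[C@@H](OC(C)=O)C1
F8 | step 8 | (1S,2S,5R)-2-methyl-5-[(2E)-penta-2,4-dien-2-yl]-2-(triethylsilyloxy)cyclohexan-1-ol | C/C(=C\C=C)[C@@H]1CC[C@](C)(O[Si](CC)(CC)CC)[C@@H](O)C1
F9 | step 8 | (1S,2S,5R)-2-methyl-5-[(2E)-penta-2,4-dien-2-yl]-2-(triethylsilyloxy)cyclohexyl trifluoromethanesulfonate | C/C(=C\C=C)[C@@H]1CC[C@](C)(O[Si](CC)(CC)CC)[C@@H](OS(=O)(=O)C(F)(F)F)C1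
F10 | step 8 | {[(1S,2R,4R)-2-bromo-1-methyl-4-[(2E)-penta-2,4-dien-2-yl]cyclohexyl]oxy}triethylsilane | C/C(=C\C=C)[C@@H]1CC[C@](C)(O[Si](CC)(CC)CC)[C@H](Br)C1
F11 | step 13 | (1S,2S,5R)-2-hydroxy-2-methyl-5-[(2E)-4-oxobut-2-en-2-yl]cyclohexyl chloromethanesulfonate | C/C(=C\C=O)[C@@H]1CC[C@](C)(O)[C@@H](OS(=O)(=O)CCl)C1
F12 | step 13 | (2E)-3-[(1R,3R,4S)-3-bromo-4-hydroxy-4-methylcyclohexyl]but-2-enal | C/C(=C\C=O)[C@@H]1CC[C@](C)(O)[C@H](Br)C1
F13 | step 13 | (1S,2R,4R)-2-bromo-4-[(2E)-4-hydroxybut-2-en-2-yl]-1-methylcyclohexan-1-ol | C/C(=C\CO)[C@@H]1CC[C@](C)(O)[C@H](Br)C1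
F14 | step 13 | (1S,2R,4R)-2-bromo-1-methyl-4-[(2E)-4-[(1-phenyl-1H-tetrazol-5-yl)sulfanyl]but-2-en-2-yl]cyclohexan-1-ol | C/C(=C\CSc1nnnn1-c2ccccc2)[C@@H]1CC[C@](C)(O)[C@H](Br)C1
F15 | step 13 | (1S,2R,4R)-2-bromo-1-methyl-4-[(2E)-4-[(1-phenyl-1H-tetrazol-5-yl)sulfonyl]but-2-en-2-yl]cyclohexan-1-ol | C/C(=C\CS(=O)(=O)c1nnnn1-c2ccccc2)[C@@H]1CC[C@](C)(O)[C@H](Br)C1
F16 | step 13 | (2S,5R)-5-bromo-2,6,6-trimethyloxane-2-carbaldehyde | O=C[C@]1(C)CC[C@@H](Br)C(C)(C)O1
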